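The earlier runs and the new flask were computed for substances that don't exist; the scatter is artificial.

The unit of time here is the half-life of the starting material, and the quantity to carry is the count of such half-lives in a run at its temperature.

| setting | ash | maple | Thursday's | Tuesday's | Saturday's |
|---|---|---|---|---|---|
| starting material | 0.35 M | 0.55 M | 0.25 M | 0.25 M | 0.25 M |
| temperature | 29 °C | 38 °C | 25 °C | 33 °C | 41 °C |
| remark | run made earlier | run made earlier |  |  |  |
| time |  |  | 50 min | 50 min | 50 min |

| run | time / min | starting material / % | intermediate / % | isomer of the product / % | target / % |
|---|---|---|---|---|---|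
| ash | 8.00 | 85 | 12 | 0 | 4 |
| ash | 15.0 | 71 | 15 | 2 | 8 |
| ash | 20.0 | 62 | 16 | 6 | 14 |
| ash | 30.0 | 52 | 18 | 7 | 22 |
| ash | 40.0 | 43 | 12 | 9 | 30 |
| ash | 50.0 | 34 | 11 | 17 | 36 |
| maple | 2.00 | 90 | 7 | 1 | 4 |
| maple | 3.00 | 83 | 11 | 3 | 2 |
| maple | 5.00 | 76 | 12 | 4 | 6 |
| maple | 8.00 | 66 | 16 | 5 | 15 |
| maple | 10.0 | 59 | 14 | 9 | 17 |
| maple | 15.0 | 41 | 14 | 11 | 28 |
| maple | 25.0 | 25 | 10 | 21 | 45 |

(each reading ± 1.5 percentage points)

* which of these there is most of at the end, counted by the starting material in it, Thursday's (target / isomer of the product / starting material / intermediate)
* which of these there is most of at the end, counted by the starting material in it, Tuesday's (target / isomer of the product / starting material / intermediate)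
* which of these there is most of at the end, counted by the starting material in it, Saturday's (target / isomer of the product / starting material / intermediate)
* amount of the one of these that there is most of at the end, in percent of the starting material charged, Thursday's
* amount of the one of these that there is most of at the end, in percent of the starting material charged, Tuesday's
* amount of the one of these that there is most of at the end, in percent of the starting material charged, Saturday's

- the numbers in the tables scatter with a standard deviation of 1.5 percentage points
- a reading or a percentage of target counts all its forms, free or not

The ash run reads starting material at 34 % at 50.0 min, which is 1.56 half-lives, so its half-life is 32.1 min. The maple run reads starting material at 25 % at 25.0 min, which gives a half-life of 12.5 min, shorter at 38 °C than at 29 °C. The two runs differ in charge as well, so it is an assumption that the charge has no effect; on that assumption the count doubles every 6.61 K. The half-life count in 50 min is then 1.02 for Thursday's flask, 2.37 for Tuesday's and 5.48 for Saturday's.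

With the main step, the fractions of the charge left as starting material are 0.492, 0.194 and 0.0224, in that order. Next comes the split of the converted material. The last readings of the maple run put target at 0.682 of target plus isomer of the product (the selectivity), and this share of the converted charge gives target 0.346, 0.550 and 0.667. Last comes the intermediate, whose late readings stand near 10.0 % of the charge. Holding that back gives target 0.278, 0.482 and 0.598. By this reckoning, Thursday's flask still holds more starting material than target, while target leads on Tuesday's and Saturday's.

The forecast names starting material at 50 % (44 % to 56 %) for Thursday's, target at 49 % (42 % to 55 %) for Tuesday's and target at 62 % (52 % to 70 %) for Saturday's. Its figures stand slightly above the reckoning here. For Saturday's it trims its estimate because “isomer/target seems to creep upward, possibly through target loss”.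

Thursday's flask gives starting material at 49.6 %. Tuesday's flask gives target at 48.2 %. Saturday's flask gives target at 55.6 %, and its isomer of the product stands at 37.6 %.

    starting material → intermediate (k = 0.0140 min⁻¹, Ea = 81.0 kJ mol⁻¹)
    intermediate ⇌ isomer of the product (K = 60.0, k = 0.0150 min⁻¹, Ea = 96.0 kJ mol⁻¹, ΔH = −51.0 kJ mol⁻¹)
    intermediate ⇌ target (K = 6.20, k = 0.0420 min⁻¹, Ea = 89.0 kJ mol⁻¹, ΔH = −12.0 kJ mol⁻¹)
    starting material → decomposition product (k = 2.10 × 10⁻⁵ min⁻¹, Ea = 106 kJ mol⁻¹)
    crystals ⇌ target, rate k5*(cs5 - [target]) while solid is left; crystals form when [target] > cs5 (solubility = 0.0510 M, k = 2.70 min⁻¹)
    (constants at 25 °C)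

Saturday's flask holds target at 0.596 of target plus isomer of the product, not 0.682, and there the forecast parts from the flask. In Thursday's flask, starting material has a half-life of 50 min by its main step at the end of the run, which makes 1.00 half-lives against the 1.02 counted. That step outruns the loss to decomposition product 670 times. Thursday's flask run at 0 °C counts 0.0743 half-lives, so 0.950 of the charge should stay as starting material; the computed amount of starting material is 96.5 %.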